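Reckon this flask from one rate, the gain of product per minute, and leave its concentrations aside.

| flask | solid substrate | reagent | initiator | remark | time |
|---|---|---|---|---|---|
| dawn | 1 mM | 1.7 mM | 15 µM | run made earlier |  |
| spring | 1 mM | 3.8 mM | 15 µM | run made earlier |  |
| autumn | 1 mM | 2.5 mM | 7.5 µM | run made earlier |  |
| flask | 1.0 mM | 2.50 mM | 15 µM |  | 3.0 min |

| run | time / min | product / % | starting material / % |
|---|---|---|---|
| dawn | 0.250 | 5.2 | 2.8 |
| dawn | 0.417 | 9.5 | 2.3 |
| dawn | 0.667 | 11.1 | 0.7 |
| dawn | 1.00 | 18.9 | 0.1 |
| dawn | 2.00 | 38.2 | 0 |
| dawn | 3.00 | 56.7 | 0.4 |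
| spring | 0.200 | 1.9 | 1.4 |
| spring | 0.667 | 14.3 | 1.0 |
| spring | 1.00 | 16.4 | 0.9 |
| spring | 1.50 | 29.1 | 1.9 |
| spring | 2.50 | 47.2 | 1.4 |
| spring | 3.00 | 57.4 | 1.2 |
| autumn | 0.667 | 11.3 | 2.4 |
| autumn | 1.33 | 22.9 | 2.1 |
| autumn | 2.00 | 38.6 | 1.2 |
| autumn | 2.50 | 46.4 | 0 |
| autumn | 3.00 | 58.4 | 0.6 |

(scatter of a reading: 1 percentage point)

- as a solid, counted per litre of solution: solid substrate
- at the start none of the solid substrate is in solution
- starting material is what solid substrate becomes in solution
- starting material means what is dissolved; the solid is not counted in it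

1. amount of product at 3.0 min, in percent of the solid substrate charged
2. concentration of starting material in solution at 3.0 min, in percent of saturation

1. The last readings of the earlier runs, each at 3.00 min, average to 0.192 mM min⁻¹. Call this the supply rate: the mean product made per litre and minute.
2. At the start, the dawn and spring runs gain 0.176 mM min⁻¹ over the first 1.00 min.
3. The spring run holds 2.24 times the reagent of the dawn run, yet its last reading is 1.01 times as high.
4. The autumn run, with half the initiator, ends at 1.02 times the mean of the other two.
5. After the first minute, the dawn and spring runs gain 0.197 mM min⁻¹, more than at the start. No slowing accumulates in these readings.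
6. The mean line stands 2.8 percentage points above the spring reading at 1.00 min, but gives 28.8 % against 29.1 % at 1.50 min.
7. Dissolved starting material in the last readings averages 0.733 % of the charge, far less than the product. It is used about as it arrives, so these readings point to dissolving of the solid substrate as the rate-limiting step. A supply that holds up points to a solution well below saturation, though these runs give no figure.
8. This flask, inside the tested charges, should give 57.5 %.

The forecast gives 57.5 % and 3 % of saturation, holding that “dissolution of the solid is rate-limiting”.

The flask gives 57.6 % of product, 0.100 points from the reckoning, at 0.853 % of saturation.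

    initiator → 2 initiating radical (k = 0.00586 s⁻¹)
    solid substrate ⇌ starting material, rate k2*(cs2 - [starting material]) while solid is left; crystals form when [starting material] > cs2 (solubility = 0.170 mM, k = 0.0193 s⁻¹)
    2 chain carrier → ended chains (k = 1.90 × 10⁷ M⁻¹ s⁻¹)
    reagent + chain carrier → product + initiating radical (k = 1.43 × 10⁶ M⁻¹ s⁻¹)
    starting material + initiating radical ⇌ chain carrier (K = 1.30 × 10⁷ M⁻¹, k = 1.15 × 10⁵ M⁻¹ s⁻¹)

In this flask the supply rate accounts for 0.576 mM of the 1.0 mM charged, and 42.3 % stands as solid at 3.00 min. A neighbouring flask holds 0.25 mM of solid substrate, its other charges as here. The supply rate would use that charge in 1.30 min, earlier than 3.0 min. That neighbouring flask gives >99.9 %, with 0 % of solid substrate and 90 % of its reagent left at 3.00 min.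

Readings and results are simulated on assumed constants, and the scatter is random.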